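The rate constants are made up; no experiment stands behind them.

If Z stands left of each arrow, the flask moves as long as Z lasts, so reckon the state at that end and treat Z.Z.E as a correction to the share of Z.E.

| setting | alpha | delta |
|---|---|---|
| Z | 0.083 M | 0.083 M |
| E | 1.30 equiv | 1.30 equiv |
| temperature | 85 °C | 100 °C |
| time | 10 min | 10 min |

    Z + E → Z.E (k1 = 2.07 M⁻¹ s⁻¹, Ea1 = 66.0 kJ mol⁻¹)
    Z + E → X (k2 = 0.365 M⁻¹ s⁻¹, Ea2 = 76.0 kJ mol⁻¹)
    Z + E → L (k3 = 0.172 M⁻¹ s⁻¹, Ea3 = 53.0 kJ mol⁻¹)
    Z + Z.E → Z.Z.E (k4 = 0.150 M⁻¹ s⁻¹, Ea4 = 64.0 kJ mol⁻¹)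
    (constants at 100 °C)

- in percentages every species weighs as the Z in it: one Z.Z.E counts as two
- the list of constants is for 100 °C, to be carried to other temperatures by the activation energies

- which flask leads in amount of Z.E, in percent of the Z charged ("all alike" within 1.5 percentage points) (alpha / delta / all alike)
- how much Z.E is there at the end, in percent of the Z charged: alpha
- how much Z.E is there at the end, in percent of the Z charged: delta

Carry the constants first. Going from delta to alpha, the step into Z.Z.E slows by 2.4, and each other constant slows by that factor raised to the ratio of its activation energy to 64.0 kJ mol⁻¹. Call K the sum of the constants for Z + E: 2.61 M⁻¹ s⁻¹ in delta, 1.06 M⁻¹ s⁻¹ in alpha.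

Now climb the ladder. At the start Z, the limiting reagent, halves in 0.0411 min in delta and 0.101 min in alpha. With c(E) down to the bare excess, the half-life of Z in alpha is 0.436 min, shorter than the run, and 22.9 of these fit into 10 min. So reckon the end state, not the clock. On the last rung Z meets Z.E as well as E, and k4/K is 0.0575 in delta.

Let s be the selectivity, the share of Z + E that gives Z.E: 79.4% in delta, 79.8% in alpha. Define the capture number as s times k4/K: 0.0457 in delta, 0.0474 in alpha. Use c(E) as the clock, with e the equivalents of E and D the Z.Z.E formed per Z charged: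

D = capture number × G
G = e ln(e/e_end) − (e − e_end), with e_end = e − 1 + D
First pass, D = 0 in e_end: G = 0.906, D = 0.0414
Second pass: G = 0.780
delta: D = 0.0356, Z.E = s(1 − D) − D = 73.0%
alpha: D = 0.0370, Z.E = 73.2%

The gap of 0.20 percentage points is smaller than the margin, so I commit to all alike.

The forecast gives 73.3% (72% to 74.5%) for alpha and 73.1% (72% to 74.5%) for delta, verdict all alike, holding that “the outcome depends on selectivity rather than time”. My figures differ from these by 0.10 points in alpha and 0.100 points in delta.

The simulation gives 73.2% in alpha and 73.1% in delta, verdict all alike. Delta holds 7.08% Z.Z.E at 10.0 min, where twice D reads 7.12%. Take delta's neighbour with 5.20 equiv of E. Its G is 0.111, so D is 0.00505, which counts as 1.01% Z.Z.E and leaves 78.5% Z.E. That neighbour ends with 0.996% Z.Z.E and 78.5% Z.E at 10.0 min.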